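**Plan**

Numbering: C1 carries C7H2–OBz, C1=C2–C3=C4 is the diene, C5 carries OBz and C6 carries OH; the target is the trans (5R,6R) isomer.
Cuts: the C5–O(benzoyl) bond goes back to a C5–C6 oxirane whose oxygen is O6. The diene goes back to an isolated C2=C3 alkene with C1 sp3. The two oxirane C–O bonds are cut last.
Enabling feature: once C1 is tetrahedral, the six-membered ring is a 1-substituted cyclohexa-2,5-diene with a mirror plane through C7, C1 and C4. C5=C6 and C2=C3 are then mirror-image (enantiotopic) alkenes, each homoallylic to the O7–H that can steer an oxidant.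
Forward: the carbocycle comes intact from benzoic acid (Birch reduction, LiAlH4). The only ring made is the oxirane, closed in step 3 and opened in step 5.
Stereochemistry: a chiral bishydroxamate–hafnium catalyst picks C5=C6 and the O7 tether fixes the face, so C6 (R) is kept to the end. SN2 opening by benzoate inverts C5 to R and tells O5 from O6.
The diene is unmasked only after the oxirane has been opened (PhSeCl addition, selenoxide syn-elimination, E2 loss of HCl). This keeps the route clear of an arene oxide and its oxepine-mediated racemisation.

Key step: step 3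

Assumption: the ligand is taken to select one alkene by analogy with acyclic (Z)-homoallylic alcohols; both ligand antipodes are commercial, so whichever delivers the oxygen to C5=C6 of this ring diene is used.

**Step 1**
Reactants: 1 benzoic acid
Product: 2 cyclohexa-2,5-diene-1-carboxylic acid (achiral)
Conditions: Na, NH3(l), EtOH, −78 to −33 °C; NH4Cl; aq HCl
Reagents that add atoms: none
Why: Birch reduction of a benzoate salt, in which the carboxylate stabilises the ipso carbanion so that protonation at C1 and C4 gives the unconjugated 2,5-diene acid, which has no stereocentre.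

**Step 2**
Reactants: 2 cyclohexa-2,5-diene-1-carboxylic acid
Product: 3 cyclohexa-2,5-dien-1-ylmethanol (achiral; C7, C1 and C4 on the mirror plane)
Conditions: LiAlH4, Et2O, 0 °C to rt; H2O, aq NaOH
Reagents that add atoms: none
Why: Hydride reduction of a carboxylic acid with LiAlH4 runs through the carboxylate, which resists deprotonation at C1, so the skipped diene should not slip into conjugation and the prochiral primary alcohol results.

**Step 3**
Reactants: 3 cyclohexa-2,5-dien-1-ylmethanol; 4 cumene hydroperoxide
Product: 5 [(1R,2S,6S)-7-oxabicyclo[4.1.0]hept-3-en-2-yl]methanol (target numbering C1 S, C5 S, C6 R; oxirane oxygen cis to the CH2OH group, C2=C3 retained)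
Conditions: Hf(OtBu)4 (10 mol %), trans-N,N'-dihydroxy-N,N'-bis(diphenylacetyl)cyclohexane-1,2-diamine (12 mol %, the enantiomer giving 5), DMPU, 4 Å MS, 4 (1.05 equiv), toluene, 0 °C
Reagents that add atoms: cumene hydroperoxide (4), CC(C)(OO)c1ccccc1
Why: The C7 alkoxide of 3 and the cumyl peroxide bind side by side to tetravalent hafnium inside the C2-symmetric bishydroxamate pocket, and the activated peroxide oxygen is handed in one concerted step to the ring alkene that the tether brings within reach. The closest known reaction type is the bishydroxamic acid/Hf(OtBu)4- or Zr(OtBu)4-catalysed asymmetric epoxidation of primary homoallylic alcohols, (Z)-alkenes included, together with its use for desymmetrising meso dienols, so that the ring-bound skipped diene is a new substrate and not a new reaction. The oxirane, the only ring formed, closes by suprafacial [2+1] transfer of one oxygen atom to C5 and C6, both C–O bonds forming together, which enforces the cis ring fusion. The face is fixed by the short O7–C7–C1 tether (oxygen cis to C7), the choice of C5=C6 over C2=C3 and hence C5 (S) and C6 (R) by the ligand, and C1 becomes S only because the mirror plane through C1 and C4 is lost. Mono-epoxidation is secured by about one equivalent of 4, and any second epoxidation should consume preferentially the minor enantiomer, whose remaining alkene is the one the catalyst prefers, so it should raise the enantiomeric purity of 5. A redox-inert d0 metal is preferred to vanadium so that radical abstraction of the doubly allylic C4–H or C1–H, and with it aromatisation to benzyl alcohol, is held back.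

**Step 4**
Reactants: 5 syn-epoxy alcohol; 6 benzoyl chloride
Product: 7 [(1R,2S,6S)-7-oxabicyclo[4.1.0]hept-3-en-2-yl]methyl benzoate
Conditions: BzCl, Et3N, DMAP (cat.), CH2Cl2, 0 °C
Reagents that add atoms: benzoyl chloride (6), O=C(Cl)c1ccccc1
Why: DMAP-catalysed acylation of a primary alcohol by an acid chloride at low temperature should leave the oxirane, the alkene and all three stereocentres untouched.

**Step 5**
Reactants: 7 epoxy benzoate; 1 benzoic acid
Product: 8 [(1S,5R,6R)-5-(benzoyloxy)-6-hydroxycyclohex-2-en-1-yl]methyl benzoate (O5 trans to O6, O6 cis to C7)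
Conditions: PhCO2H (2 equiv), Bu4N(O2CPh) (20 mol %), MeCN, 60 °C
Reagents that add atoms: benzoic acid (1), OC(=O)c1ccccc1
Why: Carboxylate SN2 opening of an epoxide under benzoic acid buffering attacks from the face opposite the oxirane oxygen, inverting C5 (S to R) and leaving the C6–O bond alone, and C5 should be preferred because its trans-diaxial transition state keeps the C1 side chain pseudoequatorial whereas attack at C6 forces it pseudoaxial, because the C7 ester inductively retards C6–O cleavage, and because that ester, being cis to the oxirane oxygen, cannot reach the back side of C6.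

**Step 6**
Reactants: 8 hydroxy dibenzoate
Product: 9 [(1S,5R,6R)-5-(benzoyloxy)-6-(triethylsilyloxy)cyclohex-2-en-1-yl]methyl benzoate
Conditions: TESOTf, 2,6-lutidine, CH2Cl2, −78 °C
Reagents that add atoms: triethylsilyl triflate, CC[Si](CC)(CC)OS(=O)(=O)C(F)(F)F
Why: Silylation of a hindered secondary alcohol with a silyl triflate and a non-nucleophilic base is fast at low temperature, which forestalls benzoyl migration, and masking O6 is needed because a free hydroxyl would trap the seleniranium ion of step 7 across the ring (C3–O6 ether) and would relay benzoyl groups under DBU in step 8, while no stereocentre is touched.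

**Step 7**
Reactants: 9 silyl ether
Product: 12 [(3R,5R,6R)-5-(benzoyloxy)-3-chloro-6-(triethylsilyloxy)cyclohex-1-en-1-yl]methyl benzoate, via chloro selenide 10 (not isolated), via selenoxide 11 (not isolated)
Conditions: PhSeCl, CH2Cl2, −78 °C; then pyridine, 30% H2O2, 0 °C to rt
Reagents that add atoms: phenylselenenyl chloride, Cl[Se]c1ccccc1 (Cl stays in 12, Se only in 10 and 11); hydrogen peroxide, OO (O only in 11)
Why: Anti addition of PhSeCl followed by selenoxide syn-elimination (the standard alkene-to-allylic-chloride sequence) should place selenium on the face opposite C7 and O6 and, by diaxial opening at C3 in the half-chair with O5 and O6 equatorial, on C2 cis to H1, so the selenoxide eliminates toward C1–H rather than toward the chlorine-bearing C3 to give C1=C2, while the regioisomeric adduct (Se on C3, Cl on C2 trans to H1) would reach the same diene in step 8 and the temporary centres C2 and C3 are erased.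

**Step 8**
Reactants: 12 allylic chloride
Product: 13 [(5R,6R)-5-(benzoyloxy)-6-(triethylsilyloxy)cyclohexa-1,3-dien-1-yl]methyl benzoate
Conditions: DBU, toluene, 80 °C
Reagents that add atoms: none
Why: E2 dehydrochlorination of a cyclohexenyl chloride to the 1,3-diene is favoured because the pseudoaxial C3–Cl is antiperiplanar to the axial C4–H in the half-chair that keeps O5 and O6 equatorial, whereas the C5 benzoate is not expelled since H6 is cis to it and the masked O6 cannot relay acyl groups.

**Step 9**
Reactants: 13 silyl-protected diene
Product: 14 [(5R,6R)-5-(benzoyloxy)-6-hydroxycyclohexa-1,3-dien-1-yl]methyl benzoate (CNP0113836.1)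
Conditions: HF·pyridine, pyridine, THF, 0 °C
Reagents that add atoms: none
Why: Fluoride-mediated cleavage of a triethylsilyl ether in a pyridine-buffered medium is neither basic enough for benzoyl migration from O5 or O7 to O6 nor acidic enough to dehydrate the dihydroarene diol to an aromatic compound, so C5 and C6 should stay (R,R).

**Compound list**

1 | benzoic acid | OC(=O)c1ccccc1 | starting material
2 | cyclohexa-2,5-diene-1-carboxylic acid | OC(=O)C1C=CCC=C1 | intermediate
3 | cyclohexa-2,5-dien-1-ylmethanol | OCC1C=CCC=C1 | intermediate
4 | cumene hydroperoxide | CC(C)(OO)c1ccccc1 | starting material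
5 | [(1R,2S,6S)-7-oxabicyclo[4.1.0]hept-3-en-2-yl]methanol | OC[C@@H]1C=CC[C@@H]2O[C@H]12 | intermediate
6 | benzoyl chloride | O=C(Cl)c1ccccc1 | starting material
7 | [(1R,2S,6S)-7-oxabicyclo[4.1.0]hept-3-en-2-yl]methyl benzoate | O=C(OC[C@@H]1C=CC[C@@H]2O[C@H]12)c1ccccc1 | intermediate
8 | [(1S,5R,6R)-5-(benzoyloxy)-6-hydroxycyclohex-2-en-1-yl]methyl benzoate | O=C(OC[C@@H]1C=CC[C@@H](OC(=O)c2ccccc2)[C@@H]1O)c1ccccc1 | intermediate
9 | [(1S,5R,6R)-5-(benzoyloxy)-6-(triethylsilyloxy)cyclohex-2-en-1-yl]methyl benzoate | O=C(OC[C@@H]1C=CC[C@@H](OC(=O)c2ccccc2)[C@@H]1O[Si](CC)(CC)CC)c1ccccc1 | intermediate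
10 | [(1S,2R,3R,5R,6R)-5-(benzoyloxy)-3-chloro-2-(phenylselanyl)-6-(triethylsilyloxy)cyclohexyl]methyl benzoate | O=C(OC[C@@H]1[C@@H]([Se]c2ccccc2)[C@H](Cl)C[C@@H](OC(=O)c2ccccc2)[C@@H]1O[Si](CC)(CC)CC)c1ccccc1 | intermediate
11 | [(1S,2R,3R,5R,6R)-5-(benzoyloxy)-3-chloro-2-(phenylseleninyl)-6-(triethylsilyloxy)cyclohexyl]methyl benzoate (both configurations at Se) | O=C(OC[C@@H]1[C@@H]([Se](=O)c2ccccc2)[C@H](Cl)C[C@@H](OC(=O)c2ccccc2)[C@@H]1O[Si](CC)(CC)CC)c1ccccc1 | intermediate
12 | [(3R,5R,6R)-5-(benzoyloxy)-3-chloro-6-(triethylsilyloxy)cyclohex-1-en-1-yl]methyl benzoate | O=C(OCC1=C[C@H](Cl)C[C@@H](OC(=O)c2ccccc2)[C@@H]1O[Si](CC)(CC)CC)c1ccccc1 | intermediate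
13 | [(5R,6R)-5-(benzoyloxy)-6-(triethylsilyloxy)cyclohexa-1,3-dien-1-yl]methyl benzoate | O=C(OCC1=CC=C[C@@H](OC(=O)c2ccccc2)[C@@H]1O[Si](CC)(CC)CC)c1ccccc1 | intermediate
14 | [(5R,6R)-5-(benzoyloxy)-6-hydroxycyclohexa-1,3-dien-1-yl]methyl benzoate | O=C(OCC1=CC=C[C@@H](OC(=O)c2ccccc2)[C@@H]1O)c1ccccc1 | target

Total step count: 9. Longest linear sequence: 9 steps (1 to 14).

**Steps most likely to fail**

**Risk 1, step 3.** The catalyst may discriminate weakly between the two enantiotopic alkenes of a compact, nearly flat ring. The skipped diene may also aromatise, or the second alkene may be epoxidised too readily.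
- The fallback sets out from 3 and comes back at 5, using known chemistry.
- Achiral hydroxyl-directed epoxidation with VO(acac)2 and tert-butyl hydroperoxide in CH2Cl2 at 0 °C forms the same two C–O bonds on the face cis to C7. It would give 5 together with its mirror image, the ent-epoxy alcohol F1.
- Lipase-catalysed acetylation (Burkholderia cepacia lipase, vinyl acetate, MTBE) would then convert the faster-reacting antipode into the ent-epoxy acetate F2.
- Unreacted 5 would be separated by chromatography and carried into step 4.

**Risk 2, step 5.** Benzoate may attack C6 in competition with C5. Benzoyl may migrate slowly between O5 and O6 at 60 °C, or base may isomerise the oxirane, which would be followed by aromatisation.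
- The fallback sets out from 7 and comes back at 8. It replaces substrate control by reagent control.
- Benzoic acid is added at 0 °C to rt in MTBE with iPr2NEt, catalysed by enantiopure N,N'-bis(3,5-di-tert-butylsalicylidene)cyclohexane-1,2-diaminocobalt. This divalent cobalt precatalyst is aerated in the presence of benzoic acid to the trivalent cobalt benzoate.
- The antipode chosen is the one that opens meso-cyclohexene oxide to the (R,R)-hydroxy benzoate, that is, the one that attacks an S-configured oxirane carbon. In 7 that carbon is C5, so catalyst and substrate preferences add up, at a temperature where acyl migration is slow.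
- No compound outside the list is made (F0).

**Risk 3, step 7.** Selenium may add to the wrong face. The seleniranium ion may be captured by the C7 benzoate carbonyl or by the silyl ether oxygen with loss of the protecting group. The selenoxide may also eliminate toward the chlorine-bearing carbon.
- The fallback sets out from 9 and comes back at 13, bypassing 12 and step 8. It is the classical bromination and double dehydrobromination used for trans-dihydrodiol esters.
- Br2 in CH2Cl2 at −78 °C should give the trans-2,3-dibromide F3.
- LiBr and Li2CO3 in DMF at 80 °C should first remove H4 and Br3 to give the allylic bromide F4, whose C2–Br is cis to H1.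
- Bromide exchange then inverts C2 to the epimeric allylic bromide F5, in which bromine is antiperiplanar to H1, and E2 loss of HBr leads to 13.
- Either trans-dibromide would therefore converge on the same diene.

**Further compounds**

F1 | step 3 | [(1S,2R,6R)-7-oxabicyclo[4.1.0]hept-3-en-2-yl]methanol (mirror image of 5) | OC[C@H]1C=CC[C@H]2O[C@@H]12
F2 | step 3 | [(1S,2R,6R)-7-oxabicyclo[4.1.0]hept-3-en-2-yl]methyl acetate | CC(=O)OC[C@H]1C=CC[C@H]2O[C@@H]12
F0 | step 5 | none | none
F3 | step 7 | [(1S,2R,3R,5R,6R)-5-(benzoyloxy)-2,3-dibromo-6-(triethylsilyloxy)cyclohexyl]methyl benzoate | O=C(OC[C@@H]1[C@@H](Br)[C@H](Br)C[C@@H](OC(=O)c2ccccc2)[C@@H]1O[Si](CC)(CC)CC)c1ccccc1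
F4 | step 7 | [(1S,2S,5R,6R)-5-(benzoyloxy)-2-bromo-6-(triethylsilyloxy)cyclohex-3-en-1-yl]methyl benzoate (Br cis to H1) | O=C(OC[C@@H]1[C@@H](Br)C=C[C@@H](OC(=O)c2ccccc2)[C@@H]1O[Si](CC)(CC)CC)c1ccccc1
F5 | step 7 | [(1S,2R,5R,6R)-5-(benzoyloxy)-2-bromo-6-(triethylsilyloxy)cyclohex-3-en-1-yl]methyl benzoate (Br trans to H1) | O=C(OC[C@@H]1[C@H](Br)C=C[C@@H](OC(=O)c2ccccc2)[C@@H]1O[Si](CC)(CC)CC)c1ccccc1
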